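## Retrosynthetic overview
1. The target is the (3S,5S), 1,3-anti diol. Global O-debenzylation leads back to its bis(benzyl ether).
2. Both carbinol centres (C3 and C5) come from one double (S)-BINAP–Ru hydrogenation of the C3/C5 β-diketone.
3. The key C4–C5 bond comes from a crossed Claisen condensation. The kinetic lithium enolate of O-benzylzingerone (C1–C4, ring A) attacks benzyl 3-[4-(benzyloxy)-3,5-dimethoxyphenyl]propanoate (C5–C7, ring B).
4. The ketone comes from zingerone and BnBr. The ester comes from syringaldehyde and malonic acid (Knoevenagel–Doebner), then C=C hydrogenation, then double benzylation.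
5. No ring is formed. Ring A (guaiacyl) and ring B (syringyl) are bought intact.

Reading of the target: the chain is numbered from the guaiacyl end. At each carbinol the priorities are OH > C4H2 > outer CH2 > H, so the SMILES decodes as 3S,5S, which is the anti diol.

## Route

Step 1
Reactants: 1 zingerone [4-(4-hydroxy-3-methoxyphenyl)butan-2-one]; 2 benzyl bromide
Product: 3 4-[4-(benzyloxy)-3-methoxyphenyl]butan-2-one
Conditions: BnBr (1.1 equiv), K2CO3 (1.5 equiv), DMF, 25 °C, 12 h
Reagents that add atoms: benzyl bromide (2), BrCc1ccccc1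
Why: Williamson ether synthesis, in which K2CO3 deprotonates only the phenol and the phenoxide displaces bromide by SN2, so the ketone is untouched and no stereocentre is formed.

Step 2
Reactants: 4 syringaldehyde (4-hydroxy-3,5-dimethoxybenzaldehyde); 5 malonic acid
Product: 7 sinapic acid [(E)-3-(4-hydroxy-3,5-dimethoxyphenyl)prop-2-enoic acid], via benzylidenemalonic acid 6 (not isolated)
Conditions: malonic acid (2.0 equiv), pyridine, piperidine (0.1 equiv), 70 °C, 4 h; product precipitated from cold dilute HCl
Reagents that add atoms: malonic acid (5), OC(=O)CC(=O)O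
Why: Knoevenagel condensation in the Doebner modification, in which the amine-catalysed condensation gives 6, 6 loses CO2 in warm pyridine to give the favoured E acid, and the 70 °C limit prevents a second decarboxylation to the vinylphenol.

Step 3
Reactants: 7 sinapic acid
Product: 8 3-(4-hydroxy-3,5-dimethoxyphenyl)propanoic acid
Conditions: H2 (1 atm), 10% Pd/C, MeOH, 25 °C, 6 h
Reagents that add atoms: none
Why: Heterogeneous catalytic hydrogenation of the conjugated C=C is fast at 1 atm, and because no benzyl group is present yet there is nothing else to reduce and no stereocentre is formed.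

Step 4
Reactants: 8 3-(4-hydroxy-3,5-dimethoxyphenyl)propanoic acid; 2 benzyl bromide
Product: 9 benzyl 3-[4-(benzyloxy)-3,5-dimethoxyphenyl]propanoate
Conditions: BnBr (2.4 equiv), K2CO3 (3.0 equiv), DMF, 60 °C, 12 h
Reagents that add atoms: benzyl bromide (2), BrCc1ccccc1
Why: Double O-alkylation (Williamson etherification of the phenoxide and SN2 esterification of the carboxylate) masks the phenol and activates the acid as an ester in one operation, and warm DMF overcomes the flanking methoxy groups.

Step 5
Reactants: 3 4-[4-(benzyloxy)-3-methoxyphenyl]butan-2-one; 9 benzyl 3-[4-(benzyloxy)-3,5-dimethoxyphenyl]propanoate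
Product: 12 1-[4-(benzyloxy)-3-methoxyphenyl]-7-[4-(benzyloxy)-3,5-dimethoxyphenyl]heptane-3,5-dione, via lithium enolate 10 (not isolated), via lithium diketonate 11 (not isolated)
Conditions: 3 (2.0 equiv), LiN(iPr)2 (2.05 equiv), THF, −78 °C, 45 min; then 9 (1.0 equiv) in THF, −78 °C → 0 °C → 23 °C, 4 h; 1 M HCl quench; surplus 3 recovered by chromatography
Reagents that add atoms: none
Why: Crossed Claisen condensation, in which the methyl group of 3 is deprotonated kinetically, the ketone enolate cannot deprotonate the less acidic ester, and irreversible deprotonation of the β-diketone by the second equivalent of enolate (giving chelated 11) pulls the reversible aldol and branched-acylation equilibria towards the linear C4–C5 product, with no stereocentre formed.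

Step 6
Reactants: 12 1-[4-(benzyloxy)-3-methoxyphenyl]-7-[4-(benzyloxy)-3,5-dimethoxyphenyl]heptane-3,5-dione
Product: 15 (3S,5S)-1-[4-(benzyloxy)-3-methoxyphenyl]-7-[4-(benzyloxy)-3,5-dimethoxyphenyl]heptane-3,5-diol, via 5-hydroxy-3-ketone 13 (not isolated), via 3-hydroxy-5-ketone 14 (not isolated)
Conditions: RuCl2[(S)-BINAP](dmf)n (1 mol%, from [RuCl2(C6H6)]2 + (S)-BINAP, DMF, 100 °C), H2 (80 atm), degassed MeOH–CH2Cl2 4:1, 50 °C, 48 h; chromatography and recrystallisation remove the trace of syn diol
Reagents that add atoms: none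
Why: Noyori asymmetric hydrogenation of a β-diketone, in which the chelated (S)-BINAP–Ru catalyst sets the first carbinol as S at either carbonyl (as in pentane-2,4-dione giving the (S,S)-diol), the second reduction is the matched case and sets the other centre S to give the anti diol, and any minor-enantiomer ketol ends up mainly as the separable syn diol, which raises the ee of 15, while benzyl ethers and arenes are inert to this catalyst.

Step 7
Reactants: 15 (3S,5S)-1-[4-(benzyloxy)-3-methoxyphenyl]-7-[4-(benzyloxy)-3,5-dimethoxyphenyl]heptane-3,5-diol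
Product: 16 (3S,5S)-1-(4-hydroxy-3-methoxyphenyl)-7-(4-hydroxy-3,5-dimethoxyphenyl)heptane-3,5-diol (target)
Conditions: H2 (1 atm), 10% Pd/C, EtOAc–EtOH 1:1, 25 °C, 8 h
Reagents that add atoms: none
Why: Catalytic hydrogenolysis cleaves both aryl benzyl ethers under neutral conditions, and the two non-benzylic secondary carbinols cannot be hydrogenolysed or epimerised, so the 3S,5S configuration is kept.

## Compound list
1 | zingerone, 4-(4-hydroxy-3-methoxyphenyl)butan-2-one | CC(=O)CCc1ccc(O)c(OC)c1 | starting material
2 | benzyl bromide | BrCc1ccccc1 | starting material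
3 | 4-[4-(benzyloxy)-3-methoxyphenyl]butan-2-one | CC(=O)CCc1ccc(OCc2ccccc2)c(OC)c1 | intermediate
4 | syringaldehyde, 4-hydroxy-3,5-dimethoxybenzaldehyde | COc1cc(C=O)cc(OC)c1O | starting material
5 | malonic acid | OC(=O)CC(=O)O | starting material
6 | 2-(4-hydroxy-3,5-dimethoxybenzylidene)malonic acid (not isolated) | COc1cc(C=C(C(=O)O)C(=O)O)cc(OC)c1O | intermediate
7 | sinapic acid, (E)-3-(4-hydroxy-3,5-dimethoxyphenyl)prop-2-enoic acid | COc1cc(/C=C/C(=O)O)cc(OC)c1O | intermediate
8 | 3-(4-hydroxy-3,5-dimethoxyphenyl)propanoic acid | COc1cc(CCC(=O)O)cc(OC)c1O | intermediate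
9 | benzyl 3-[4-(benzyloxy)-3,5-dimethoxyphenyl]propanoate | COc1cc(CCC(=O)OCc2ccccc2)cc(OC)c1OCc1ccccc1 | intermediate
10 | lithium 4-[4-(benzyloxy)-3-methoxyphenyl]but-1-en-2-olate, kinetic enolate of 3 (not isolated) | [Li+].[O-]C(=C)CCc1ccc(OCc2ccccc2)c(OC)c1 | intermediate
11 | chelated lithium (Z)-enolate of diketone 12 (not isolated) | [Li+].COc1cc(CCC(=O)/C=C(\[O-])CCc2cc(OC)c(OCc3ccccc3)c(OC)c2)ccc1OCc1ccccc1 | intermediate
12 | 1-[4-(benzyloxy)-3-methoxyphenyl]-7-[4-(benzyloxy)-3,5-dimethoxyphenyl]heptane-3,5-dione (largely enolised) | COc1cc(CCC(=O)CC(=O)CCc2cc(OC)c(OCc3ccccc3)c(OC)c2)ccc1OCc1ccccc1 | intermediate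
13 | (5S)-1-[4-(benzyloxy)-3-methoxyphenyl]-7-[4-(benzyloxy)-3,5-dimethoxyphenyl]-5-hydroxyheptan-3-one (not isolated) | COc1cc(CCC(=O)C[C@@H](O)CCc2cc(OC)c(OCc3ccccc3)c(OC)c2)ccc1OCc1ccccc1 | intermediate
14 | (5S)-7-[4-(benzyloxy)-3-methoxyphenyl]-1-[4-(benzyloxy)-3,5-dimethoxyphenyl]-5-hydroxyheptan-3-one (not isolated) | COc1cc(CC[C@H](O)CC(=O)CCc2cc(OC)c(OCc3ccccc3)c(OC)c2)ccc1OCc1ccccc1 | intermediate
15 | (3S,5S)-1-[4-(benzyloxy)-3-methoxyphenyl]-7-[4-(benzyloxy)-3,5-dimethoxyphenyl]heptane-3,5-diol | COc1cc(CC[C@H](O)C[C@@H](O)CCc2cc(OC)c(OCc3ccccc3)c(OC)c2)ccc1OCc1ccccc1 | intermediate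
16 | (3S,5S)-1-(4-hydroxy-3-methoxyphenyl)-7-(4-hydroxy-3,5-dimethoxyphenyl)heptane-3,5-diol | COc1cc(CC[C@H](O)C[C@@H](O)CCc2cc(OC)c(O)c(OC)c2)ccc1O | target

## Totals and risks
Total step count: 7.
Longest linear sequence: 6 steps (4 → 7 → 8 → 9 → 12 → 15 → 16).

**Risk 1, step 5.** Both partners of the crossed Claisen condensation are enolisable, so conversion or the linear/branched ratio may be poor.
- The fallback sets out from 9, with 3 as partner, and comes back at 12.
- Ester 9 is reduced with iBu2AlH (1.1 equiv, CH2Cl2, −78 °C) to 3-[4-(benzyloxy)-3,5-dimethoxyphenyl]propanal F1.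
- Enolate 10, made as in step 5 from only 1.1 equiv of 3, adds to this aldehyde within minutes at −78 °C in a lithium aldol addition.
- The adduct is racemic 1-[4-(benzyloxy)-3-methoxyphenyl]-7-[4-(benzyloxy)-3,5-dimethoxyphenyl]-5-hydroxyheptan-3-one F2.
- Oxidation of this ketol with 2-iodoxybenzoic acid (EtOAc, 75 °C) gives 12, and both stereocentres are still set in step 6.

**Risk 2, step 6.** The large flanking groups or low solubility may slow the second reduction or erode the anti:syn ratio.
- The fallback sets out from 12 and comes back at 15.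
- The hydrogenation is stopped after about one equivalent of H2 (same catalyst, 10 atm, 30 °C). Ketols 13 and 14 are isolated together by chromatography and unreacted 12 is recycled.
- The mixture is reduced with Me4NBH(OAc)3 in MeCN–AcOH 1:1 at −30 °C (Evans–Saksena reduction). The existing (S)-carbinol binds the boron and delivers hydride intramolecularly through a chair transition state, which gives the 1,3-anti diol.
- Ketols 13 and 14 differ only in which end is already reduced, so both converge on 15.
- New compounds on this way: none F0.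

**Risk 3, step 2.** In the Knoevenagel–Doebner reaction the free para-phenol deactivates the aldehyde, and the product can decarboxylate further.
- The fallback sets out from 4 and comes back at 9, bypassing 7 and 8.
- Compound 4 is benzylated with 2 (K2CO3, DMF, 60 °C) to 4-(benzyloxy)-3,5-dimethoxybenzaldehyde F3.
- Horner–Wadsworth–Emmons olefination with benzyl (diethoxyphosphoryl)acetate (NaH, THF, 0 °C) gives benzyl (E)-3-[4-(benzyloxy)-3,5-dimethoxyphenyl]prop-2-enoate F4.
- Homogeneous hydrogenation with RhCl(PPh3)3 (5 mol%, H2 4 atm, toluene–EtOH, 50 °C) saturates only the C=C, leaves both benzyl groups in place, and gives 9.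

## Further compounds
F1 | step 5 | 3-[4-(benzyloxy)-3,5-dimethoxyphenyl]propanal | COc1cc(CCC=O)cc(OC)c1OCc1ccccc1
F2 | step 5 | racemic 1-[4-(benzyloxy)-3-methoxyphenyl]-7-[4-(benzyloxy)-3,5-dimethoxyphenyl]-5-hydroxyheptan-3-one | COc1cc(CCC(=O)CC(O)CCc2cc(OC)c(OCc3ccccc3)c(OC)c2)ccc1OCc1ccccc1
F0 | step 6 | none | none
F3 | step 2 | 4-(benzyloxy)-3,5-dimethoxybenzaldehyde | COc1cc(C=O)cc(OC)c1OCc1ccccc1
F4 | step 2 | benzyl (E)-3-[4-(benzyloxy)-3,5-dimethoxyphenyl]prop-2-enoate | COc1cc(/C=C/C(=O)OCc2ccccc2)cc(OC)c1OCc1ccccc1
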